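**Plan**

- Retrosynthesis: after the benzyl ether, O1–C2 (ring C) and C4a–C5 (ring A) are cut together. Ring A has oxygen on C5, C7 and C8a and the acyl carbon C4 on C4a, so it is an acylphloroglucinol, the Claisen isomer of a 6-(acylmethyl)-4-hydroxy-2-pyrone that already contains C5–C8a and all three oxygens.
- Further cuts: C2–C3 (aroylation of a pyrone trianion by a methyl ester), C3'–O (copper-mediated aryl ether closure of the dioxane), C7''–C8'' (aldol) and O4'–C8'' (phenol alkylation).
- Forward: the 1,4-dioxane ring is built first on the bromovanillate, its ester is joined to 6-acetonyl-4-hydroxy-2-pyrone, rings A and C then form in one pot, and hydrogenolysis ends the route.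
- Stereochemistry: C7'' and C8'' both come from one Evans syn aldol reaction with (S)-4-benzyl-2-oxazolidinone; the dioxane closure breaks no bond at either centre, so the syn adduct becomes the trans (7''R,8''R) dioxane.

Key step: step 9

Remark: polycarbonyl compounds are drawn as keto tautomers although they exist largely as enols or metal chelates; atom labels follow flavonolignan numbering (chromone C2–C8a, primed ring B, double-primed phenylpropanoid unit).

**Route**

Step 1
Reactants: 1 (S)-4-benzyl-2-oxazolidinone; 2 bromoacetyl bromide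
Product: 4 (S)-4-benzyl-3-(bromoacetyl)oxazolidin-2-one, via lithium oxazolidinide 3 (not isolated)
Conditions: n-BuLi, THF, −78 °C; then 2, −78 → 0 °C
Reagents that add atoms: none
Why: N-acylation of the lithiated oxazolidinone occurs at the acyl bromide carbon, which is far more electrophilic than the CH2Br carbon, as in the usual preparation of N-haloacetyl imides.

Step 2
Reactants: 5 methyl 3-bromo-4-hydroxy-5-methoxybenzoate; 4 (S)-4-benzyl-3-(bromoacetyl)oxazolidin-2-one
Product: 6 methyl 4-{2-[(4S)-4-benzyl-2-oxooxazolidin-3-yl]-2-oxoethoxy}-3-bromo-5-methoxybenzoate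
Conditions: K2CO3, acetone, 40 °C
Reagents that add atoms: none
Why: Williamson ether synthesis in which the phenoxide displaces the activated α-bromide by SN2 and fixes the O4'–C8'' bond next to the methoxy group, while carbonate in acetone leaves imide and methyl ester intact.

Step 3
Reactants: 6 methyl 4-{2-[(4S)-4-benzyl-2-oxooxazolidin-3-yl]-2-oxoethoxy}-3-bromo-5-methoxybenzoate; 7 4-benzyloxy-3-methoxybenzaldehyde (O-benzylvanillin)
Product: 9 methyl 4-{[(1R,2S)-1-(4-benzyloxy-3-methoxyphenyl)-3-[(4S)-4-benzyl-2-oxooxazolidin-3-yl]-1-hydroxy-3-oxopropan-2-yl]oxy}-3-bromo-5-methoxybenzoate (syn aldol adduct), via dibutylboron Z-enolate 8 (not isolated)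
Conditions: Bu2BOTf, Et3N, CH2Cl2, −78 → 0 °C; then 7, −78 → 0 °C; H2O2, MeOH, pH 7 buffer, 0 °C
Reagents that add atoms: none
Why: Evans syn aldol reaction in which the Z boron enolate reacts through a chair Zimmerman–Traxler transition state on the face away from the benzyl group of the (S)-auxiliary, setting C8'' (S in the imide) and C7'' (R) in the syn relationship.

Step 4
Reactants: 9 syn aldol adduct
Product: 10 methyl 4-{[(1R,2R)-1-(4-benzyloxy-3-methoxyphenyl)-1,3-dihydroxypropan-2-yl]oxy}-3-bromo-5-methoxybenzoate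
Conditions: NaBH4, THF–H2O (4:1), 0 °C → rt
Reagents that add atoms: none
Why: Reductive cleavage of the N-acyl oxazolidinone by borohydride in wet THF reduces only the activated imide carbonyl and releases the auxiliary, the electron-rich methyl benzoate and the aryl bromide being inert; the descriptor at C8'' changes to R only through the priority change.

Step 5
Reactants: 10 the 1,3-diol
Product: 11 methyl 4-{[(1R,2R)-1-(4-benzyloxy-3-methoxyphenyl)-3-(tert-butyldimethylsilyloxy)-1-hydroxypropan-2-yl]oxy}-3-bromo-5-methoxybenzoate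
Conditions: TBSCl, imidazole, DMF, 0 °C
Reagents that add atoms: tert-butyldimethylsilyl chloride CC(C)(C)[Si](C)(C)Cl
Why: Silylation with TBSCl and imidazole selects the unhindered primary hydroxyl over the secondary benzylic one, leaving only the benzylic oxygen free for ring closure.

Step 6
Reactants: 11 the bromo alcohol
Product: 12 methyl (2R,3R)-3-(4-benzyloxy-3-methoxyphenyl)-2-[(tert-butyldimethylsilyloxy)methyl]-8-methoxy-2,3-dihydro-1,4-benzodioxine-6-carboxylate
Conditions: CuI (10 mol %), 1,10-phenanthroline (20 mol %), Cs2CO3, toluene, 110 °C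
Reagents that add atoms: none
Why: Intramolecular Ullmann-type C–O coupling in which the benzylic alkoxide on monovalent copper replaces the ortho bromide in a six-membered closure; no bond at C7'' or C8'' is broken, so the syn ether gives the trans (2R,3R) benzodioxane.

Step 7
Reactants: 13 triacetic acid lactone (4-hydroxy-6-methyl-2-pyrone); 14 N-methoxy-N-methylacetamide
Product: 16 4-hydroxy-6-(2-oxopropyl)-2H-pyran-2-one, via dilithio pyrone dianion 15 (not isolated)
Conditions: LiN(iPr)2 (2.3 equiv), THF, −78 → −30 °C; then 14, −78 → 0 °C; 1 M HCl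
Reagents that add atoms: none
Why: C-acylation of the pyrone dianion at its 6-methyl carbanion, the most nucleophilic site, by a Weinreb amide whose stable tetrahedral adduct prevents over-addition.

Step 8
Reactants: 16 4-hydroxy-6-(2-oxopropyl)-2H-pyran-2-one; 12 the benzodioxane methyl ester
Product: 18 6-{4-[(2R,3R)-3-(4-benzyloxy-3-methoxyphenyl)-2-[(tert-butyldimethylsilyloxy)methyl]-8-methoxy-2,3-dihydro-1,4-benzodioxin-6-yl]-2,4-dioxobutyl}-4-hydroxy-2H-pyran-2-one, via trilithio ketopyrone trianion 17 (not isolated)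
Conditions: 16 (2.5 equiv), LiN(iPr)2 (7.7 equiv), THF, −78 → 0 °C; then 12 (1 equiv), −78 → 0 °C; cold 1 M HCl to pH 3
Reagents that add atoms: none
Why: Claisen condensation of a polycarbonyl polyanion in which the last-formed, most basic carbanion at the terminal methyl attacks the methyl ester to form C2–C3, the excess trianion taking up the acidic proton of the new 1,3-diketone.

Step 9
Reactants: 18 the 6-(4-aryl-2,4-dioxobutyl)-4-hydroxy-2-pyrone
Product: 22 2-[(2R,3R)-3-(4-benzyloxy-3-methoxyphenyl)-2-(hydroxymethyl)-8-methoxy-2,3-dihydro-1,4-benzodioxin-6-yl]-5,7-dihydroxy-4H-chromen-4-one (4''-O-benzyl-5'-methoxyhydnocarpin), via methyl tetraoxononanoate 19 (not isolated), via trihydroxyphenyl diketone 20 (not isolated), via silylated flavone 21 (not isolated)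
Conditions: Mg(OMe)2 (8 equiv), MeOH, 65 °C; then HCl (to 0.3 M), MeOH, 50 °C
Reagents that add atoms: none
Why: Proposed new method: Mg(OMe)2 should open the 2-pyrone at the lactone carbonyl to the magnesium-chelated methyl tetraoxo ester 19, the C4a carbanion between the C4 and C8a carbonyls attacks the ester carbon C5 with loss of methoxide, and enolisation gives the aromatic trihydroxyphenyl diketone 20; dilute acid then adds the C8a hydroxyl to the C2 carbonyl and removes water, and the same methanolic HCl solvolyses the silyl ether. The closest known reactions are the Mg(OMe)2-induced Claisen recyclisation of 6-acetonyl-4-hydroxy-2-pyrone to 2,4,6-trihydroxyacetophenone and the acid cyclodehydration of o-hydroxyaryl 1,3-diketones that ends a Baker–Venkataraman flavone synthesis; their combination on a chain lengthened by an aroyl carbonyl is untested. Ring A closes by a 6-exo-trig Claisen acylation (C4a–C5) and ring C by a 6-exo-trig addition of oxygen to the C2 carbonyl followed by dehydration (O1–C2). No stereocentre is created, and C7'' and C8'' carry no enolisable hydrogen and stay as set in step 3. The step needs the Claisen mode to win over the aldol modes C6 onto C4, C8 onto C2 and C3 onto C7: magnesium holds each ketone as a chelated, non-electrophilic enolate so that the ester is the only acceptor, and the aryl-conjugated C2 carbonyl is the poorest ketone electrophile of the chain.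

Step 10
Reactants: 22 4''-O-benzyl-5'-methoxyhydnocarpin
Product: 23 5'-methoxyhydnocarpin
Conditions: H2 (1 atm), Pd/C (10 %), THF–MeOH, rt
Reagents that add atoms: none
Why: Hydrogenolysis of the benzyl aryl ether over Pd/C is much faster than reduction of the chromone C2=C3 bond or cleavage of the cyclic secondary benzylic C7''–O bond, so only the benzyl group should be lost.

**Compound list**

1 | (S)-4-benzyl-2-oxazolidinone | O=C1N[C@@H](Cc2ccccc2)CO1 | starting material
2 | bromoacetyl bromide | BrCC(Br)=O | starting material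
3 | lithium salt of 1 (not isolated) | [Li+].O=C1[N-][C@@H](Cc2ccccc2)CO1 | intermediate
4 | (S)-4-benzyl-3-(bromoacetyl)oxazolidin-2-one | O=C(CBr)N1C(=O)OC[C@@H]1Cc1ccccc1 | intermediate
5 | methyl 3-bromo-4-hydroxy-5-methoxybenzoate | COC(=O)c1cc(Br)c(O)c(OC)c1 | starting material
6 | methyl 4-{2-[(4S)-4-benzyl-2-oxooxazolidin-3-yl]-2-oxoethoxy}-3-bromo-5-methoxybenzoate | COC(=O)c1cc(Br)c(OCC(=O)N2C(=O)OC[C@@H]2Cc2ccccc2)c(OC)c1 | intermediate
7 | 4-benzyloxy-3-methoxybenzaldehyde (O-benzylvanillin) | COc1cc(C=O)ccc1OCc1ccccc1 | starting material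
8 | dibutylboron (Z)-enolate of 6 (not isolated) | CCCCB(CCCC)O/C(=C\Oc1c(Br)cc(cc1OC)C(=O)OC)N1C(=O)OC[C@@H]1Cc1ccccc1 | intermediate
9 | syn aldol adduct, (2S,3R) in the acyl chain, (4S) auxiliary | COC(=O)c1cc(Br)c(O[C@@H]([C@H](O)c2ccc(OCc3ccccc3)c(OC)c2)C(=O)N2C(=O)OC[C@@H]2Cc2ccccc2)c(OC)c1 | intermediate
10 | methyl 4-{[(1R,2R)-1-(4-benzyloxy-3-methoxyphenyl)-1,3-dihydroxypropan-2-yl]oxy}-3-bromo-5-methoxybenzoate | COC(=O)c1cc(Br)c(O[C@@H]([C@H](O)c2ccc(OCc3ccccc3)c(OC)c2)CO)c(OC)c1 | intermediate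
11 | methyl 4-{[(1R,2R)-1-(4-benzyloxy-3-methoxyphenyl)-3-(tert-butyldimethylsilyloxy)-1-hydroxypropan-2-yl]oxy}-3-bromo-5-methoxybenzoate | COC(=O)c1cc(Br)c(O[C@@H]([C@H](O)c2ccc(OCc3ccccc3)c(OC)c2)CO[Si](C)(C)C(C)(C)C)c(OC)c1 | intermediate
12 | methyl (2R,3R)-3-(4-benzyloxy-3-methoxyphenyl)-2-[(tert-butyldimethylsilyloxy)methyl]-8-methoxy-2,3-dihydro-1,4-benzodioxine-6-carboxylate | COc1cc([C@H]2Oc3cc(C(=O)OC)cc(OC)c3O[C@@H]2CO[Si](C)(C)C(C)(C)C)ccc1OCc1ccccc1 | intermediate
13 | triacetic acid lactone (4-hydroxy-6-methyl-2-pyrone) | Cc1cc(O)cc(=O)o1 | starting material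
14 | N-methoxy-N-methylacetamide | CON(C)C(C)=O | starting material
15 | dilithium dianion of 13 (not isolated) | [Li+].[Li+].[CH2-]c1cc([O-])cc(=O)o1 | intermediate
16 | 4-hydroxy-6-(2-oxopropyl)-2H-pyran-2-one | CC(=O)Cc1cc(O)cc(=O)o1 | intermediate
17 | trilithium trianion of 16 (not isolated) | [Li+].[Li+].[Li+].[CH2-]C(=O)[CH-]c1cc([O-])cc(=O)o1 | intermediate
18 | 6-{4-[(2R,3R)-3-(4-benzyloxy-3-methoxyphenyl)-2-[(tert-butyldimethylsilyloxy)methyl]-8-methoxy-2,3-dihydro-1,4-benzodioxin-6-yl]-2,4-dioxobutyl}-4-hydroxy-2H-pyran-2-one (key-step precursor) | COc1cc([C@H]2Oc3cc(C(=O)CC(=O)Cc4cc(O)cc(=O)o4)cc(OC)c3O[C@@H]2CO[Si](C)(C)C(C)(C)C)ccc1OCc1ccccc1 | intermediate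
19 | methyl 9-[(2R,3R)-3-(4-benzyloxy-3-methoxyphenyl)-2-[(tert-butyldimethylsilyloxy)methyl]-8-methoxy-2,3-dihydro-1,4-benzodioxin-6-yl]-3,5,7,9-tetraoxononanoate, as its magnesium chelate (not isolated) | COc1cc([C@H]2Oc3cc(C(=O)CC(=O)CC(=O)CC(=O)CC(=O)OC)cc(OC)c3O[C@@H]2CO[Si](C)(C)C(C)(C)C)ccc1OCc1ccccc1 | intermediate
20 | 1-[(2R,3R)-3-(4-benzyloxy-3-methoxyphenyl)-2-[(tert-butyldimethylsilyloxy)methyl]-8-methoxy-2,3-dihydro-1,4-benzodioxin-6-yl]-3-(2,4,6-trihydroxyphenyl)propane-1,3-dione (not isolated) | COc1cc([C@H]2Oc3cc(C(=O)CC(=O)c4c(O)cc(O)cc4O)cc(OC)c3O[C@@H]2CO[Si](C)(C)C(C)(C)C)ccc1OCc1ccccc1 | intermediate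
21 | 4''-O-benzyl-9''-O-(tert-butyldimethylsilyl)-5'-methoxyhydnocarpin (not isolated) | COc1cc([C@H]2Oc3cc(-c4cc(=O)c5c(O)cc(O)cc5o4)cc(OC)c3O[C@@H]2CO[Si](C)(C)C(C)(C)C)ccc1OCc1ccccc1 | intermediate
22 | 4''-O-benzyl-5'-methoxyhydnocarpin (key-step product) | COc1cc([C@H]2Oc3cc(-c4cc(=O)c5c(O)cc(O)cc5o4)cc(OC)c3O[C@@H]2CO)ccc1OCc1ccccc1 | intermediate
23 | 5'-methoxyhydnocarpin | COc1cc([C@H]2Oc3cc(-c4cc(=O)c5c(O)cc(O)cc5o4)cc(OC)c3O[C@@H]2CO)ccc1O | target

**Step count and risks**

Total steps: 10. Longest linear sequence: 9 (steps 1–6, 8, 9, 10); step 7 is a one-step branch that joins at step 8.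

Steps most likely to fail:

1. Step 9. The open-chain tetraoxo ester may close through an aldol mode (resorcylate or biaryl formation) instead of the Claisen mode, the pyrone anion may resist methanolysis, or the acid stage may ionise the benzylic C7''–O bond. Fallback with known chemistry, setting out from 12 and returning at 20: 12 is saponified (LiOH, THF–H2O) to the carboxylic acid F1. 1-Chloro-N,N,2-trimethylprop-1-enylamine in CH2Cl2 converts it under neutral conditions into the acid chloride F2. F2 is added at −78 °C to the lithium polyanion of commercial 2,4,6-trihydroxyacetophenone (LiN(SiMe3)2, THF), where C-aroylation of the acetyl carbanion should give diketone 20. The methanolic HCl stage of step 9 then leads through 21 to 22. Ring A is here bought ready-made, and the enolate aroylation and cyclodehydration sequence is an established way to 5,7-dihydroxyflavones.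

2. Step 8. Proton transfer may quench the trianion, or attack on the electron-rich trialkoxybenzoate may be slow, so that conversion stays low or O-acylation competes. Fallback setting out from 12 and returning at 18: the chain is joined at the aldehyde oxidation level. iBu2AlH (CH2Cl2, −78 °C) reduces 12 to the benzylic alcohol F3, and MnO2 (CH2Cl2) oxidises it to the aldehyde F4. Trianion 17 adds to F4 at −78 °C in a fast aldol addition to give the β-hydroxy ketone F5 (both carbinol epimers, which is of no consequence). IBX in EtOAc oxidises the benzylic carbinol to the 1,3-diketone, which is 18.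

3. Step 6. The hindered secondary alkoxide may couple slowly, so that protodebromination or a base-induced 1,3-shift of the silyl group with closure through the primary oxygen takes over. Fallback setting out from 11 and returning at 12: the roles of the partners are reversed. Miyaura borylation of 11 (Pd(dppf)Cl2, B2pin2, KOAc, dioxane, 90 °C) gives the pinacol boronate F6, and NaBO3·4H2O (THF–H2O, rt) oxidises it to the phenol F7. BF3·OEt2 (CH2Cl2, −40 °C) ionises the electron-rich benzylic alcohol, and the phenol captures the 4-benzyloxy-3-methoxybenzyl cation anti to the silyloxymethyl group. C8'' is not involved and directs formation of the trans isomer 12.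

**Further compounds**

F1 | step 9 | (2R,3R)-3-(4-benzyloxy-3-methoxyphenyl)-2-[(tert-butyldimethylsilyloxy)methyl]-8-methoxy-2,3-dihydro-1,4-benzodioxine-6-carboxylic acid | COc1cc([C@H]2Oc3cc(C(=O)O)cc(OC)c3O[C@@H]2CO[Si](C)(C)C(C)(C)C)ccc1OCc1ccccc1
F2 | step 9 | (2R,3R)-3-(4-benzyloxy-3-methoxyphenyl)-2-[(tert-butyldimethylsilyloxy)methyl]-8-methoxy-2,3-dihydro-1,4-benzodioxine-6-carbonyl chloride | COc1cc([C@H]2Oc3cc(C(=O)Cl)cc(OC)c3O[C@@H]2CO[Si](C)(C)C(C)(C)C)ccc1OCc1ccccc1
F3 | step 8 | [(2R,3R)-3-(4-benzyloxy-3-methoxyphenyl)-2-[(tert-butyldimethylsilyloxy)methyl]-8-methoxy-2,3-dihydro-1,4-benzodioxin-6-yl]methanol | COc1cc([C@H]2Oc3cc(CO)cc(OC)c3O[C@@H]2CO[Si](C)(C)C(C)(C)C)ccc1OCc1ccccc1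
F4 | step 8 | (2R,3R)-3-(4-benzyloxy-3-methoxyphenyl)-2-[(tert-butyldimethylsilyloxy)methyl]-8-methoxy-2,3-dihydro-1,4-benzodioxine-6-carbaldehyde | COc1cc([C@H]2Oc3cc(C=O)cc(OC)c3O[C@@H]2CO[Si](C)(C)C(C)(C)C)ccc1OCc1ccccc1
F5 | step 8 | 6-{4-[(2R,3R)-3-(4-benzyloxy-3-methoxyphenyl)-2-[(tert-butyldimethylsilyloxy)methyl]-8-methoxy-2,3-dihydro-1,4-benzodioxin-6-yl]-4-hydroxy-2-oxobutyl}-4-hydroxy-2H-pyran-2-one (both carbinol epimers) | COc1cc([C@H]2Oc3cc(C(O)CC(=O)Cc4cc(O)cc(=O)o4)cc(OC)c3O[C@@H]2CO[Si](C)(C)C(C)(C)C)ccc1OCc1ccccc1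
F6 | step 6 | methyl 4-{[(1R,2R)-1-(4-benzyloxy-3-methoxyphenyl)-3-(tert-butyldimethylsilyloxy)-1-hydroxypropan-2-yl]oxy}-3-methoxy-5-(4,4,5,5-tetramethyl-1,3,2-dioxaborolan-2-yl)benzoate | COC(=O)c1cc(B2OC(C)(C)C(C)(C)O2)c(O[C@@H]([C@H](O)c2ccc(OCc3ccccc3)c(OC)c2)CO[Si](C)(C)C(C)(C)C)c(OC)c1
F7 | step 6 | methyl 4-{[(1R,2R)-1-(4-benzyloxy-3-methoxyphenyl)-3-(tert-butyldimethylsilyloxy)-1-hydroxypropan-2-yl]oxy}-3-hydroxy-5-methoxybenzoate | COC(=O)c1cc(O)c(O[C@@H]([C@H](O)c2ccc(OCc3ccccc3)c(OC)c2)CO[Si](C)(C)C(C)(C)C)c(OC)c1
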